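**Retrosynthetic overview**
- Last C–C bond: the C4(upper)–C6(lower) interflavan bond, from a flavan-4-yl cation (4β-benzylthio ether, silver activation) and the lower flavan, followed by global O-debenzylation.
- Each flavan partner comes from a 2,3-cis-flavan-3-ol by DDQ oxidation at C4; the 3-OH is set by hydride reduction of a flavan-3-one.
- Key disconnection (both units): C3–C4 together with O1–C2, giving a salicylaldehyde and a β-nitrostyrene. C3 is the carbon of nitromethane, used as a masked acyl anion (nitronate, later converted to C=O by a Nef reaction) that joins two aldehyde carbons: ArCHO (C2) and the salicylaldehyde CHO (C4).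
- Ring order: rings A and B are bought as aldehydes; ring C of each unit is closed in the oxa-Michael/nitroaldol cascade, which also sets C2; the two units are joined last.

Assumption: BnBr, BnOH, BnSH, MeOH and water are treated as reagents and carry no compound number.

**Route**

Step 1
Reactants: 1 2,3,4-trihydroxybenzaldehyde
Product: 2 3,4-bis(benzyloxy)-2-hydroxybenzaldehyde
Conditions: BnBr (2.1 equiv), K2CO3 (2.2 equiv), DMF, 0 °C → rt
Reagents that add atoms: benzyl bromide, BrCc1ccccc1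
Why: Williamson ether synthesis; the 4-OH (para to the formyl group) and the 3-OH are alkylated, while the 2-OH is held in a hydrogen bond to the aldehyde and stays free for the later ring closure.

Step 2
Reactants: 3 4-(benzyloxy)benzaldehyde; 4 nitromethane
Product: 5 (E)-1-(benzyloxy)-4-(2-nitroethenyl)benzene
Conditions: MeNO2 (5 equiv), NH4OAc (0.5 equiv), AcOH, 100 °C
Reagents that add atoms: none
Why: Henry (nitroaldol) condensation with dehydration gives the thermodynamically favoured E-nitroalkene and attaches the nitromethane carbon (future C3) to the future C2.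

Step 3
Reactants: 6 3,4-bis(benzyloxy)benzaldehyde; 4 nitromethane
Product: 7 (E)-1,2-bis(benzyloxy)-4-(2-nitroethenyl)benzene
Conditions: MeNO2 (5 equiv), NH4OAc (0.5 equiv), AcOH, 100 °C
Reagents that add atoms: none
Why: Henry (nitroaldol) condensation with dehydration, as in step 2, gives the E-nitroalkene for the lower unit.

Step 4
Reactants: 2 3,4-bis(benzyloxy)-2-hydroxybenzaldehyde; 5 (E)-1-(benzyloxy)-4-(2-nitroethenyl)benzene
Product: 8 (2R)-7,8-bis(benzyloxy)-2-[4-(benzyloxy)phenyl]-3-nitro-2H-chromene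
Conditions: (S)-1-methyl-2-[(pyrrolidin-2-yl)methylsulfanyl]imidazole (20 mol %; the mirror-image catalyst if the first run shows the 2S sense), salicylic acid (20 mol %), DMSO, rt → 40 °C, 3 d; recrystallise to ≥98% ee
Reagents that add atoms: none
Why: Organocatalytic tandem oxa-Michael/Henry (nitroaldol) condensation: the amine forms an iminium ion with 2, the phenol oxygen adds to the nitroalkene under the chiral pyrrolidine and sets C2 as R, and the resulting nitronate carbon, a masked acyl anion that step 5 unmasks to the C3 carbonyl, attacks the former aldehyde carbon to close ring C through the C3–C4 bond before the amine is eliminated.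

Step 5
Reactants: 8 (2R)-7,8-bis(benzyloxy)-2-[4-(benzyloxy)phenyl]-3-nitro-2H-chromene
Product: 10 (2R)-7,8-bis(benzyloxy)-2-[4-(benzyloxy)phenyl]chroman-3-one, via trans-3-nitroflavan 9 (not isolated)
Conditions: NaBH4, silica gel, CHCl3–i-PrOH, 0 °C; then NaOMe (1.1 equiv), MeOH, 0 °C, 10 min; then TiCl3, NH4OAc, H2O–THF (pH 5–6), 0 °C → rt
Reagents that add atoms: water, O
Why: Conjugate hydride reduction of the nitroalkene followed by a reductive Nef reaction (trivalent titanium reduces the nitronate to the imine, which hydrolyses in the buffer) turns the nitro-bearing C3 into the ketone with only brief, cold exposure to base, so the enolisable C2 centre is kept.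

Step 6
Reactants: 10 (2R)-7,8-bis(benzyloxy)-2-[4-(benzyloxy)phenyl]chroman-3-one
Product: 11 (2R,3R)-7,8-bis(benzyloxy)-2-[4-(benzyloxy)phenyl]chroman-3-ol
Conditions: LiBH(s-Bu)3 (L-Selectride), LiBr, THF, −78 °C; aq NH4Cl
Reagents that add atoms: none
Why: Diastereoselective ketone reduction; the bulky trialkylborohydride attacks from the face opposite the 2-aryl group, giving the 3-OH cis to the aryl group (new C3 = R), the standard entry to 2,3-cis flavan-3-ols.

Step 7
Reactants: 11 (2R,3R)-7,8-bis(benzyloxy)-2-[4-(benzyloxy)phenyl]chroman-3-ol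
Product: 13 (2R,3S,4S)-4-(benzylsulfanyl)-7,8-bis(benzyloxy)-2-[4-(benzyloxy)phenyl]chroman-3-ol, via 4β-methoxy ether 12 (not isolated)
Conditions: DDQ (1.5 equiv), CH2Cl2–MeOH (9:1), rt; filter through basic alumina; then BnSH (3 equiv), BF3·OEt2 (0.2 equiv), CH2Cl2, −20 °C
Reagents that add atoms: phenylmethanethiol, SCc1ccccc1
Why: DDQ benzylic oxidation (hydride abstraction at C4 gives a quinone-methide-type cation stabilised by the 7-OBn group, trapped by methanol as 12) followed by Lewis-acid thiolysis through the same cation, the thiol entering on the face anti to the 3-OH and 2-aryl groups to set the 3,4-trans (4β) thioether.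

Step 8
Reactants: 2 3,4-bis(benzyloxy)-2-hydroxybenzaldehyde; 7 (E)-1,2-bis(benzyloxy)-4-(2-nitroethenyl)benzene
Product: 14 (2R)-7,8-bis(benzyloxy)-2-[3,4-bis(benzyloxy)phenyl]-3-nitro-2H-chromene
Conditions: (S)-1-methyl-2-[(pyrrolidin-2-yl)methylsulfanyl]imidazole (20 mol %; same catalyst enantiomer as in step 4), salicylic acid (20 mol %), DMSO, rt → 40 °C, 3 d; recrystallise to ≥98% ee
Reagents that add atoms: none
Why: Organocatalytic tandem oxa-Michael/Henry (nitroaldol) condensation as in step 4: C2 is set as R in the oxa-Michael step and the nitronate carbon (masked acyl anion, future C3) closes ring C onto the former aldehyde carbon.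

Step 9
Reactants: 14 (2R)-7,8-bis(benzyloxy)-2-[3,4-bis(benzyloxy)phenyl]-3-nitro-2H-chromene
Product: 16 (2R)-7,8-bis(benzyloxy)-2-[3,4-bis(benzyloxy)phenyl]chroman-3-one, via trans-3-nitroflavan 15 (not isolated)
Conditions: NaBH4, silica gel, CHCl3–i-PrOH, 0 °C; then NaOMe (1.1 equiv), MeOH, 0 °C, 10 min; then TiCl3, NH4OAc, H2O–THF (pH 5–6), 0 °C → rt
Reagents that add atoms: water, O
Why: Conjugate hydride reduction and reductive Nef reaction as in step 5 unmask C3 as the ketone while C2 is kept.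

Step 10
Reactants: 16 (2R)-7,8-bis(benzyloxy)-2-[3,4-bis(benzyloxy)phenyl]chroman-3-one
Product: 17 (2R,3R)-7,8-bis(benzyloxy)-2-[3,4-bis(benzyloxy)phenyl]chroman-3-ol
Conditions: LiBH(s-Bu)3 (L-Selectride), LiBr, THF, −78 °C; aq NH4Cl
Reagents that add atoms: none
Why: Diastereoselective ketone reduction as in step 6; hydride adds anti to the 2-aryl group and sets C3 as R (2,3-cis).

Step 11
Reactants: 17 (2R,3R)-7,8-bis(benzyloxy)-2-[3,4-bis(benzyloxy)phenyl]chroman-3-ol
Product: 18 (2R,3R,4S)-4,7,8-tris(benzyloxy)-2-[3,4-bis(benzyloxy)phenyl]chroman-3-ol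
Conditions: DDQ (1.5 equiv), BnOH (5 equiv), CH2Cl2, rt
Reagents that add atoms: benzyl alcohol, OCc1ccccc1
Why: DDQ benzylic oxidation at C4 with benzyl alcohol as the trap, which adds to the quinone-methide-type cation anti to the 3-OH and 2-aryl groups and sets C4 as S (4β, 3,4-trans); the benzyl ether keeps this oxygen inert in step 12 and is removed in step 13.

Step 12
Reactants: 13 (2R,3S,4S)-4-(benzylsulfanyl)-7,8-bis(benzyloxy)-2-[4-(benzyloxy)phenyl]chroman-3-ol; 18 (2R,3R,4S)-4,7,8-tris(benzyloxy)-2-[3,4-bis(benzyloxy)phenyl]chroman-3-ol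
Product: 19 octa-O-benzyl ether of 20 (all phenolic OH and the lower 4-OH as OBn; both 3-OH free; all six stereocentres as in 20)
Conditions: AgBF4 (2.5 equiv), 2,6-di-tert-butyl-4-methylpyridine (3 equiv), 4 Å molecular sieves, THF, −20 → 0 °C, dark, 18 in excess (3 equiv, recovered); aq NaHCO3
Reagents that add atoms: none
Why: Thiophilic activation of a 4-thioflavan and Friedel–Crafts capture of the flavan-4-yl cation: monovalent silver removes benzylthiolate from 13 only (the benzylic ether of 18 is untouched and the pyridine base takes up the acid formed), and C6 of 18 (ortho to 7-OBn, para to the ring oxygen, C5 being shielded by the peri 4-OBn) attacks the cation from the face anti to the 3-OH and 2-aryl groups, giving the 3,4-trans (4β→6) interflavan bond.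

Step 13
Reactants: 19 octa-O-benzyl ether of 20
Product: 20 (2R,3R,4S)-2-(3,4-dihydroxyphenyl)-6-[(2R,3R,4S)-3,7,8-trihydroxy-2-(4-hydroxyphenyl)chroman-4-yl]chromane-3,4,7,8-tetrol
Conditions: H2 (1 atm), Pd(OH)2/C, THF–MeOH (1:1), rt, stopped at full debenzylation; filter through diatomaceous earth under argon
Reagents that add atoms: none
Why: Catalytic hydrogenolysis of the eight benzyl ethers; the unhindered O–CH2Ph bonds cleave faster than the ring C4–O bond, and the neutral medium with short contact time protects the benzylic 4-OH and the interflavan bond, no stereocentre being touched.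

**Compound list**

1 | 2,3,4-trihydroxybenzaldehyde | O=Cc1ccc(O)c(O)c1O | starting material
2 | 3,4-bis(benzyloxy)-2-hydroxybenzaldehyde | O=Cc1ccc(OCc2ccccc2)c(OCc2ccccc2)c1O | intermediate
3 | 4-(benzyloxy)benzaldehyde | O=Cc1ccc(OCc2ccccc2)cc1 | starting material
4 | nitromethane | C[N+](=O)[O-] | starting material
5 | (E)-1-(benzyloxy)-4-(2-nitroethenyl)benzene | [O-][N+](=O)/C=C/c1ccc(OCc2ccccc2)cc1 | intermediate
6 | 3,4-bis(benzyloxy)benzaldehyde | O=Cc1ccc(OCc2ccccc2)c(OCc2ccccc2)c1 | starting material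
7 | (E)-1,2-bis(benzyloxy)-4-(2-nitroethenyl)benzene | [O-][N+](=O)/C=C/c1ccc(OCc2ccccc2)c(OCc2ccccc2)c1 | intermediate
8 | (2R)-7,8-bis(benzyloxy)-2-[4-(benzyloxy)phenyl]-3-nitro-2H-chromene | C(c1ccccc1)Oc1ccc([C@H]2Oc3c(ccc(OCc4ccccc4)c3OCc3ccccc3)C=C2[N+](=O)[O-])cc1 | intermediate
9 | (2R,3S)-7,8-bis(benzyloxy)-2-[4-(benzyloxy)phenyl]-3-nitrochromane (trans; the C3 epimer is equally usable) | C(c1ccccc1)Oc1ccc([C@H]2Oc3c(ccc(OCc4ccccc4)c3OCc3ccccc3)C[C@@H]2[N+](=O)[O-])cc1 | intermediate
10 | (2R)-7,8-bis(benzyloxy)-2-[4-(benzyloxy)phenyl]chroman-3-one | C(c1ccccc1)Oc1ccc([C@H]2Oc3c(ccc(OCc4ccccc4)c3OCc3ccccc3)CC2=O)cc1 | intermediate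
11 | (2R,3R)-7,8-bis(benzyloxy)-2-[4-(benzyloxy)phenyl]chroman-3-ol (2,3-cis) | C(c1ccccc1)Oc1ccc([C@H]2Oc3c(ccc(OCc4ccccc4)c3OCc3ccccc3)C[C@H]2O)cc1 | intermediate
12 | (2R,3R,4S)-7,8-bis(benzyloxy)-2-[4-(benzyloxy)phenyl]-4-methoxychroman-3-ol (2,3-cis-3,4-trans) | C(c1ccccc1)Oc1ccc([C@H]2Oc3c(ccc(OCc4ccccc4)c3OCc3ccccc3)[C@H](OC)[C@H]2O)cc1 | intermediate
13 | (2R,3S,4S)-4-(benzylsulfanyl)-7,8-bis(benzyloxy)-2-[4-(benzyloxy)phenyl]chroman-3-ol (2,3-cis-3,4-trans) | C(c1ccccc1)Oc1ccc([C@H]2Oc3c(ccc(OCc4ccccc4)c3OCc3ccccc3)[C@H](SCc3ccccc3)[C@H]2O)cc1 | intermediate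
14 | (2R)-7,8-bis(benzyloxy)-2-[3,4-bis(benzyloxy)phenyl]-3-nitro-2H-chromene | C(c1ccccc1)Oc1ccc([C@H]2Oc3c(ccc(OCc4ccccc4)c3OCc3ccccc3)C=C2[N+](=O)[O-])cc1OCc1ccccc1 | intermediate
15 | (2R,3S)-7,8-bis(benzyloxy)-2-[3,4-bis(benzyloxy)phenyl]-3-nitrochromane (trans; the C3 epimer is equally usable) | C(c1ccccc1)Oc1ccc([C@H]2Oc3c(ccc(OCc4ccccc4)c3OCc3ccccc3)C[C@@H]2[N+](=O)[O-])cc1OCc1ccccc1 | intermediate
16 | (2R)-7,8-bis(benzyloxy)-2-[3,4-bis(benzyloxy)phenyl]chroman-3-one | C(c1ccccc1)Oc1ccc([C@H]2Oc3c(ccc(OCc4ccccc4)c3OCc3ccccc3)CC2=O)cc1OCc1ccccc1 | intermediate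
17 | (2R,3R)-7,8-bis(benzyloxy)-2-[3,4-bis(benzyloxy)phenyl]chroman-3-ol (2,3-cis) | C(c1ccccc1)Oc1ccc([C@H]2Oc3c(ccc(OCc4ccccc4)c3OCc3ccccc3)C[C@H]2O)cc1OCc1ccccc1 | intermediate
18 | (2R,3R,4S)-4,7,8-tris(benzyloxy)-2-[3,4-bis(benzyloxy)phenyl]chroman-3-ol (2,3-cis-3,4-trans) | C(c1ccccc1)Oc1ccc([C@H]2Oc3c(ccc(OCc4ccccc4)c3OCc3ccccc3)[C@H](OCc3ccccc3)[C@H]2O)cc1OCc1ccccc1 | intermediate
19 | octa-O-benzyl ether of 20 (upper unit 7,8,4'-OBn; lower unit 4,7,8,3',4'-OBn; both 3-OH free; configuration as in 20) | c5ccccc5COc1ccc([C@H]2Oc3c(ccc(OCc5ccccc5)c3OCc5ccccc5)[C@H](c3cc4c(c(OCc5ccccc5)c3OCc5ccccc5)O[C@H](c3ccc(OCc5ccccc5)c(OCc5ccccc5)c3)[C@H](O)[C@H]4OCc5ccccc5)[C@H]2O)cc1 | intermediate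
20 | (2R,3R,4S)-2-(3,4-dihydroxyphenyl)-6-[(2R,3R,4S)-3,7,8-trihydroxy-2-(4-hydroxyphenyl)chroman-4-yl]chromane-3,4,7,8-tetrol (CNP0275688.1) | Oc1ccc([C@H]2Oc3c(ccc(O)c3O)[C@H](c3cc4c(c(O)c3O)O[C@H](c3ccc(O)c(O)c3)[C@H](O)[C@H]4O)[C@H]2O)cc1 | target

**Step count and risks**

Total step count: 13. Longest linear sequence: 7 steps (1 → 4 → 5 → 6 → 7 → 12 → 13; the lower arm 1 → 8 → 9 → 10 → 11 → 12 → 13 is equally long).

The three steps most likely to fail:

Step 4. The asymmetric cascade may be slow with the electron-rich aldehyde 2 and may give an ee too low to upgrade by crystallisation. Fallback: starting again from 2 and 5, the cascade is run with the achiral base DABCO (MeCN, 40 °C), which gives the racemic nitrochromene F1. Preparative chromatography on a chiral stationary phase (supercritical CO2/MeOH) then delivers 8, where the route is rejoined, and the mirror-image (2S)-nitrochromene F2, which is set aside.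

Step 5. The nitronate formed during the Nef sequence can open ring C by loss of the aryloxide (retro-oxa-Michael), and the ketone can enolise; either erodes C2. Fallback: from 8, zinc dust in AcOH–THF at 0 °C reduces the conjugated nitroalkene directly to the ketoxime F3 without any nitronate or base. Buffered aqueous TiCl3 (NH4OAc, rt) then cleaves the N–O bond and hydrolyses the imine, rejoining the route at 10.

Step 12. The cation from 13 may self-condense, attack C5, or the acid formed may ionise the 4-OBn group of 18. Fallback: the order of interflavan coupling and lower C4 oxygenation is reversed. The methoxy ether 12 (here isolated after the DDQ stage of step 7) and the flavan-3-ol 17 (3 equiv) are coupled with BF3·OEt2 (CH2Cl2, −40 → 0 °C), neither partner carrying a second ionisable C4–O bond, to give the hepta-O-benzyl 4-deoxy dimer F4. DDQ and BnOH then oxidise F4 at its only benzylic CH2 (C4 of the lower unit; the upper C4–H lies in the plane of ring A and is not abstracted), rejoining the route at 19.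

**Further compounds**

F1 | step 4 | racemic 7,8-bis(benzyloxy)-2-[4-(benzyloxy)phenyl]-3-nitro-2H-chromene | C(c1ccccc1)Oc1ccc(C2Oc3c(ccc(OCc4ccccc4)c3OCc3ccccc3)C=C2[N+](=O)[O-])cc1
F2 | step 4 | (2S)-7,8-bis(benzyloxy)-2-[4-(benzyloxy)phenyl]-3-nitro-2H-chromene | C(c1ccccc1)Oc1ccc([C@@H]2Oc3c(ccc(OCc4ccccc4)c3OCc3ccccc3)C=C2[N+](=O)[O-])cc1
F3 | step 5 | (2R)-7,8-bis(benzyloxy)-2-[4-(benzyloxy)phenyl]chroman-3-one oxime | C(c1ccccc1)Oc1ccc([C@H]2Oc3c(ccc(OCc4ccccc4)c3OCc3ccccc3)CC2=NO)cc1
F4 | step 12 | hepta-O-benzyl 4-deoxy analogue of 19 (lower unit C4 = CH2; configuration otherwise as in 19) | c5ccccc5COc1ccc([C@H]2Oc3c(ccc(OCc5ccccc5)c3OCc5ccccc5)[C@H](c3cc4c(c(OCc5ccccc5)c3OCc5ccccc5)O[C@H](c3ccc(OCc5ccccc5)c(OCc5ccccc5)c3)[C@H](O)C4)[C@H]2O)cc1
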